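**Retrosynthetic overview**

1. After a final fluoride desilylation, the seven-membered carbocycle (C1, C5, C6, C7, C8, C9, C10; daucane numbering, C1 = quaternary ring-fusion carbon, C5 = ring-fusion CH) is opened at C6–C7 and at the C8–O bond. This gives a monocyclic cyclopentane dienal, a protected vanilloyl chloride and water.
2. Enabling feature: the ester carbon C6 and the tertiary carbinol C8 sit 1,3 across C7 with both oxygens on one face, and C8 is allylic to C9=C10. This O–C6–C7–C8(O)–C9=C10 array is what an O-acylated aldehyde carbon (C6) leaves when it adds to the CH2 end of a (Z)-2-methyl-1,3-diene (C7=C8–C9=C10) and its own ester carbonyl captures the allyl cation at C8; that ester is the vanillate of the target.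
3. The dienal comes from 3-methylcyclopent-2-en-1-one. Catalytic asymmetric conjugate addition of a 1-silylvinyl group sets C1; C5 (orthoformate addition to the enolate) and C4 (isopropyl addition) are relayed from it; the silylvinyl group is then converted via the alkyne into the (Z)-diene.
4. Stereocentres: C1 by catalysis; C5 and C4 by substrate control; C6 and C8 together in the key step.
5. Order of ring formation: cyclopentane (bought) first; seven-membered carbocycle last, closed together with a temporary 1,3-dioxan-2-ylium ring that is hydrolysed in the same operation.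

Key step: step 11

Remark: locants C1–C10 follow the daucane skeleton (C4 = carbinol carbon bearing isopropyl, C6 = acyloxy carbon, C8 = methyl carbinol carbon, α = face of H5); it is assumed that the enantiomer of the chiral NHC ligand that delivers (S)-5 is chosen.

**Route**

Step 1
Reactants: 1 3-methylcyclopent-2-en-1-one; 2 ethynyltrimethylsilane
Product: 5 (S)-trimethyl({3-methyl-3-[1-(trimethylsilyl)ethenyl]cyclopent-1-en-1-yl}oxy)silane, via vinylalane 3 (not isolated), via aluminium enolate 4 (not isolated)
Conditions: 2, i-Bu2AlH, hexane, 55 °C; then 1, Cu(OTf)2 (5 mol %), chiral sulfonate-bearing imidazolinium salt (NHC ligand precursor, 5.5 mol %), THF, −30 °C; then TMSOTf, −78 → 0 °C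
Reagents that add atoms: trimethylsilyl triflate (C[Si](C)(C)OS(=O)(=O)C(F)(F)F)
Why: Hydroalumination places aluminium on the silicon-bearing alkyne carbon, NHC–copper-catalysed asymmetric conjugate addition of the 1-silylvinylalane to the β-methyl enone sets the quaternary centre C1 under catalyst control, and O-silylation of aluminium enolate 4 fixes the enolate on the C5 side.

Step 2
Reactants: 5 (S)-silyl enol ether; 6 trimethyl orthoformate
Product: 7 (2S,3S)-2-(dimethoxymethyl)-3-methyl-3-[1-(trimethylsilyl)ethenyl]cyclopentan-1-one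
Conditions: TMSOTf (10 mol %), CH2Cl2, −78 °C
Reagents that add atoms: none
Why: Mukaiyama-type addition of the silyl enol ether to the dimethoxycarbenium ion installs C6 at the aldehyde oxidation level, the electrophile approaching C5 anti to the bulky 1-silylvinyl group so that C6 ends cis to the C1 methyl (the epimerisable centre should prefer the same arrangement).

Step 3
Reactants: 7 keto acetal; 8 isopropylmagnesium chloride
Product: 9 (1R,2R,3S)-2-(dimethoxymethyl)-3-methyl-1-(propan-2-yl)-3-[1-(trimethylsilyl)ethenyl]cyclopentan-1-ol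
Conditions: 8, CeCl3 (anhydrous), THF, −78 → 0 °C; aq NH4Cl
Reagents that add atoms: none
Why: Organocerium 1,2-addition (CeCl3 suppresses enolisation and β-hydride reduction) should occur from the face opposite the adjacent dimethoxymethyl group and the C1 methyl, so that isopropyl enters trans to C6 and the C4 hydroxyl ends cis to it by substrate control.

Step 4
Reactants: 9 hydroxy acetal
Product: 10 (1R,2R,3S)-2-(dimethoxymethyl)-3-(1-iodoethenyl)-3-methyl-1-(propan-2-yl)cyclopentan-1-ol
Conditions: NIS, MeCN, 0 °C, dark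
Reagents that add atoms: N-iodosuccinimide (O=C1CCC(=O)N1I)
Why: Electrophilic ipso-iododesilylation of the vinylsilane (β-silyl cation, then loss of silicon) turns the steric control element into a 1-iodovinyl group while no other alkene is present.

Step 5
Reactants: 10 vinyl iodide
Product: 11 (1R,2R,3S)-2-(dimethoxymethyl)-3-ethynyl-3-methyl-1-(propan-2-yl)cyclopentan-1-ol
Conditions: LDA (LiN(i-Pr)2, 3 equiv), THF, −78 → 0 °C; aq NH4Cl
Reagents that add atoms: none
Why: Anti-periplanar E2 dehydroiodination of the 2-iodo-1-alkene gives the terminal alkyne on the quaternary carbon, and no stereocentre is at risk because C5 is not enolisable at the acetal stage.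

Step 6
Reactants: 11 alkynyl acetal
Product: 13 (1R,2S,5R)-2-ethynyl-2-methyl-5-(propan-2-yl)-5-[(triethylsilyl)oxy]cyclopentane-1-carbaldehyde, via pyridinium salt 12 (not isolated)
Conditions: TESOTf (3 equiv), 2,6-lutidine (4 equiv), CH2Cl2, 0 °C; then H2O
Reagents that add atoms: triethylsilyl triflate (CC[Si](CC)(CC)OS(=O)(=O)C(F)(F)F); water (O)
Why: The silyl triflate silylates the tertiary alcohol and ionises the dimethyl acetal, 2,6-lutidine traps the methoxycarbenium ion as pyridinium salt 12, and water hydrolyses this to the aldehyde under base-buffered conditions (silyl triflate/pyridine deacetalisation) that should not epimerise C5.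

Step 7
Reactants: 13 alkynyl aldehyde; 14 2-bromopropene
Product: 15 (1R,2S,5R)-2-methyl-2-(3-methylbut-3-en-1-yn-1-yl)-5-(propan-2-yl)-5-[(triethylsilyl)oxy]cyclopentane-1-carbaldehyde
Conditions: Pd(PPh3)2Cl2 (5 mol %), CuI (10 mol %), Et3N, THF, rt
Reagents that add atoms: none
Why: Sonogashira coupling of the terminal alkyne with the vinyl bromide attaches C8, C7 and the C8 methyl as a conjugated enyne, the hindered aldehyde being inert to Pd/Cu/tertiary amine at room temperature.

Step 8
Reactants: 15 enynal
Product: 16 (1R,2R,5R)-2-methyl-2-[(1Z)-3-methylbuta-1,3-dien-1-yl]-5-(propan-2-yl)-5-[(triethylsilyl)oxy]cyclopentane-1-carbaldehyde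
Conditions: H2 (1 atm), Pd/CaCO3 poisoned with Pb(OAc)2 (Lindlar catalyst), quinoline, EtOAc, rt
Reagents that add atoms: none
Why: Syn-addition of hydrogen on the poisoned palladium surface (Lindlar semi-hydrogenation) should reduce only the alkyne and give the (Z)-diene, which holds the isopropenyl CH2 within reach of the aldehyde.

Step 9
Reactants: 17 vanillic acid (4-hydroxy-3-methoxybenzoic acid)
Product: 19 4-[(tert-butyldimethylsilyl)oxy]-3-methoxybenzoic acid, via bis-silyl derivative 18 (not isolated)
Conditions: TBSCl (2.5 equiv), imidazole, DMF, rt; then AcOH/THF/H2O (3:1:1), rt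
Reagents that add atoms: tert-butyldimethylsilyl chloride (CC(C)(C)[Si](C)(C)Cl)
Why: Silylation of phenol and acid followed by selective solvolysis of the labile silyl ester leaves the aryl silyl ether (standard phenol protection).

Step 10
Reactants: 19 silyl-protected vanillic acid
Product: 20 4-[(tert-butyldimethylsilyl)oxy]-3-methoxybenzoyl chloride
Conditions: (COCl)2, DMF (cat.), CH2Cl2, 0 °C → rt; volatiles removed
Reagents that add atoms: oxalyl chloride (O=C(Cl)C(=O)Cl)
Why: Vilsmeier-type activation with oxalyl chloride/DMF converts the acid into the aroyl chloride, and the aryl silyl ether should tolerate these conditions.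

Step 11
Reactants: 16 (Z)-dienal; 20 aroyl chloride
Product: 24 (3R,3aS,4S,6R,8aR)-6-hydroxy-6,8a-dimethyl-3-(propan-2-yl)-3-[(triethylsilyl)oxy]-1,2,3,3a,4,5,6,8a-octahydroazulen-4-yl 4-[(tert-butyldimethylsilyl)oxy]-3-methoxybenzoate, via 1-chloroalkyl ester 21 (not isolated), via dioxanylium triflate 22 (not isolated), via tertiary ester isomer 23 (not isolated)
Conditions: 20 (1.05 equiv), ZnCl2 (10 mol %), CH2Cl2, −20 °C; AgOTf (1.1 equiv), 2,6-di-tert-butyl-4-methylpyridine (0.2 equiv), −78 → −40 °C; aq NaHCO3, THF, 0 °C; DBU (0.2 equiv), PhMe, rt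
Reagents that add atoms: water (O)
Why: Proposed new method: ZnCl2-catalysed addition of aroyl chloride 20 to the aldehyde gives 1-chloroalkyl ester 21, AgOTf ionises it to an acyloxycarbenium ion at C6, the CH2 terminus C7 of the (Z)-2-methyldiene attacks this ion (7-endo-trig cation–olefin closure of the carbocycle), and the tertiary allyl cation C8–C9–C10 is captured at C8 by the ester carbonyl oxygen (6-exo closure of the temporary 1,3-dioxan-2-ylium ring of 22), in sum a cationic [4+2] addition of the O=C–O–C6 unit across C7=C8. The closest known reaction types are the Prins cyclisation of oxocarbenium ions, the Lewis-acid addition of acylals and 1-haloalkyl ethers to alkenes and allylsilanes, the polar [4+2] cycloaddition of N-acyliminium ions with alkenes to 1,3-oxazinium salts and Woodward–Prévost acyloxonium capture; their union on an acyloxycarbenium ion in a seven-membered ring closure has not been shown. C6 is set in the C–C bond formation by a chair-like transition state in which C7 is anti to C4 and the acyloxy group anti to C1, so that only hydrogen lies between the fully substituted C1 and C4, which places the ester on the face of H5 (6S). C8 is set by the tether, because the carbonyl oxygen hangs from O6 and reaches the allyl cation only at C8 (six-membered ring, whereas C10 would need an eight-membered one) and only from the face of O6, so the cis-1,3 relationship (8R) and the position of the C9=C10 bond follow, while the C4 silyl ether oxygen cannot reach C8 across the trans ring fusion. Aqueous hydrolysis of 22 through its hemiorthoester releases the C8 hydroxyl (its oxygen comes from the aroyl carbonyl), and DBU moves the acyl group of any tertiary ester 23 to the less hindered secondary oxygen at C6 by a 1,3-acyl shift. The step needs attack at C7 rather than C9 (secured by the tertiary allylic cation and by the Z alkene that holds C7 near C6), O-acylation ahead of a Lewis-acid ene reaction (weak ZnCl2, low temperature) and a non-nucleophilic triflate counter-ion that makes 22 the sink.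

Step 12
Reactants: 24 bis-silyl hydroxy ester
Product: 25 (3R,3aS,4S,6R,8aR)-3,6-dihydroxy-6,8a-dimethyl-3-(propan-2-yl)-1,2,3,3a,4,5,6,8a-octahydroazulen-4-yl 4-hydroxy-3-methoxybenzoate (target)
Conditions: TBAF (3 equiv), AcOH (3 equiv), THF, 0 °C → rt
Reagents that add atoms: none
Why: Fluoride cleaves the aryl and the tertiary alkyl silyl ethers (Si–F bond formation) while the acetic acid buffer should keep the aryl ester and the tertiary allylic alcohol intact, and no stereocentre is touched.

**Compound list**

1 | 3-methylcyclopent-2-en-1-one | CC1=CC(=O)CC1 | starting material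
2 | ethynyltrimethylsilane | C#C[Si](C)(C)C | starting material
3 | diisobutyl[1-(trimethylsilyl)ethenyl]aluminium | C=C([Si](C)(C)C)[Al](CC(C)C)CC(C)C | intermediate
4 | diisobutylaluminium (S)-3-methyl-3-[1-(trimethylsilyl)ethenyl]cyclopent-1-en-1-olate | C=C([Si](C)(C)C)[C@@]1(C)CCC(O[Al](CC(C)C)CC(C)C)=C1 | intermediate
5 | (S)-trimethyl({3-methyl-3-[1-(trimethylsilyl)ethenyl]cyclopent-1-en-1-yl}oxy)silane | C=C([Si](C)(C)C)[C@@]1(C)CCC(O[Si](C)(C)C)=C1 | intermediate
6 | trimethyl orthoformate | COC(OC)OC | starting material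
7 | (2S,3S)-2-(dimethoxymethyl)-3-methyl-3-[1-(trimethylsilyl)ethenyl]cyclopentan-1-one | C=C([Si](C)(C)C)[C@@]1(C)CCC(=O)[C@@H]1C(OC)OC | intermediate
8 | isopropylmagnesium chloride | CC(C)[Mg]Cl | starting material
9 | (1R,2R,3S)-2-(dimethoxymethyl)-3-methyl-1-(propan-2-yl)-3-[1-(trimethylsilyl)ethenyl]cyclopentan-1-ol | C=C([Si](C)(C)C)[C@@]1(C)CC[C@@](O)(C(C)C)[C@@H]1C(OC)OC | intermediate
10 | (1R,2R,3S)-2-(dimethoxymethyl)-3-(1-iodoethenyl)-3-methyl-1-(propan-2-yl)cyclopentan-1-ol | C=C(I)[C@@]1(C)CC[C@@](O)(C(C)C)[C@@H]1C(OC)OC | intermediate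
11 | (1R,2R,3S)-2-(dimethoxymethyl)-3-ethynyl-3-methyl-1-(propan-2-yl)cyclopentan-1-ol | C#C[C@@]1(C)CC[C@@](O)(C(C)C)[C@@H]1C(OC)OC | intermediate
12 | 1-[methoxy(cyclopentyl)methyl]-2,6-dimethylpyridinium triflate derived from 11 (C4 oxygen silylated; both epimers at the N,O-acetal carbon) | C#C[C@@]1(C)CC[C@@](O[Si](CC)(CC)CC)(C(C)C)[C@@H]1C(OC)[n+]2c(C)cccc2C.[O-]S(=O)(=O)C(F)(F)F | intermediate
13 | (1R,2S,5R)-2-ethynyl-2-methyl-5-(propan-2-yl)-5-[(triethylsilyl)oxy]cyclopentane-1-carbaldehyde | C#C[C@@]1(C)CC[C@@](O[Si](CC)(CC)CC)(C(C)C)[C@@H]1C=O | intermediate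
14 | 2-bromopropene | C=C(C)Br | starting material
15 | (1R,2S,5R)-2-methyl-2-(3-methylbut-3-en-1-yn-1-yl)-5-(propan-2-yl)-5-[(triethylsilyl)oxy]cyclopentane-1-carbaldehyde | C=C(C)C#C[C@@]1(C)CC[C@@](O[Si](CC)(CC)CC)(C(C)C)[C@@H]1C=O | intermediate
16 | (1R,2R,5R)-2-methyl-2-[(1Z)-3-methylbuta-1,3-dien-1-yl]-5-(propan-2-yl)-5-[(triethylsilyl)oxy]cyclopentane-1-carbaldehyde | C=C(C)/C=C\[C@@]1(C)CC[C@@](O[Si](CC)(CC)CC)(C(C)C)[C@@H]1C=O | intermediate
17 | vanillic acid (4-hydroxy-3-methoxybenzoic acid) | COc1cc(C(=O)O)ccc1O | starting material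
18 | tert-butyldimethylsilyl 4-[(tert-butyldimethylsilyl)oxy]-3-methoxybenzoate | COc1cc(C(=O)O[Si](C)(C)C(C)(C)C)ccc1O[Si](C)(C)C(C)(C)C | intermediate
19 | 4-[(tert-butyldimethylsilyl)oxy]-3-methoxybenzoic acid | COc1cc(C(=O)O)ccc1O[Si](C)(C)C(C)(C)C | intermediate
20 | 4-[(tert-butyldimethylsilyl)oxy]-3-methoxybenzoyl chloride | COc1cc(C(=O)Cl)ccc1O[Si](C)(C)C(C)(C)C | intermediate
21 | chloro[(1R,2R,5R)-2-methyl-2-[(1Z)-3-methylbuta-1,3-dien-1-yl]-5-(propan-2-yl)-5-[(triethylsilyl)oxy]cyclopentyl]methyl 4-[(tert-butyldimethylsilyl)oxy]-3-methoxybenzoate (both epimers at the chloro carbon) | C=C(C)/C=C\[C@@]1(C)CC[C@@](O[Si](CC)(CC)CC)(C(C)C)[C@@H]1C(Cl)OC(=O)c2ccc(O[Si](C)(C)C(C)(C)C)c(OC)c2 | intermediate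
22 | 2-aryl-1,3-dioxan-2-ylium triflate bridging O6 and O8 of the new cycloheptene (C6 S, C8 R; aryl = 4-[(tert-butyldimethylsilyl)oxy]-3-methoxyphenyl) | COc1cc(C2=[O+][C@@]3(C)C=C[C@@]4(C)CC[C@@](O[Si](CC)(CC)CC)(C(C)C)[C@@H]4[C@H](C3)O2)ccc1O[Si](C)(C)C(C)(C)C.[O-]S(=O)(=O)C(F)(F)F | intermediate
23 | regioisomer of 24 with the aroyl group on the tertiary C8 oxygen and a free 6α-hydroxyl (same configuration at all five stereocentres) | O[C@H]1C[C@@](C)(OC(=O)c2ccc(O[Si](C)(C)C(C)(C)C)c(OC)c2)C=C[C@@]3(C)CC[C@@](O[Si](CC)(CC)CC)(C(C)C)[C@H]13 | intermediate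
24 | (3R,3aS,4S,6R,8aR)-6-hydroxy-6,8a-dimethyl-3-(propan-2-yl)-3-[(triethylsilyl)oxy]-1,2,3,3a,4,5,6,8a-octahydroazulen-4-yl 4-[(tert-butyldimethylsilyl)oxy]-3-methoxybenzoate | COc1cc(C(=O)O[C@H]2C[C@@](C)(O)C=C[C@@]3(C)CC[C@@](O[Si](CC)(CC)CC)(C(C)C)[C@H]23)ccc1O[Si](C)(C)C(C)(C)C | intermediate
25 | (3R,3aS,4S,6R,8aR)-3,6-dihydroxy-6,8a-dimethyl-3-(propan-2-yl)-1,2,3,3a,4,5,6,8a-octahydroazulen-4-yl 4-hydroxy-3-methoxybenzoate | COc1cc(C(=O)O[C@H]2C[C@@](C)(O)C=C[C@@]3(C)CC[C@@](O)(C(C)C)[C@H]23)ccc1O | target

**Step count and risks**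

Total step count: 12 (ten on the main line, two for the aroyl chloride). Longest linear sequence: 10 steps (1–8, 11, 12).

Steps most likely to fail:

1. Step 11 (Proposed new method). What may go wrong: attack on the other face of the acyloxycarbenium ion (6-epi series); loss of a proton from the allyl cation before the ester carbonyl closes (ene-type dienes); C-acylation of the diene; incomplete acyl shift from the tertiary to the secondary oxygen after hydrolysis. The fallback uses known reactions, sets out from 16 and returns at 24. Me2AlCl (CH2Cl2, −78 °C) would promote the intramolecular carbonyl-ene cyclisation of 16, the C8 methyl giving up a hydrogen, to dienol F1 with the 6α-hydroxyl, an exocyclic methylene at C8 and the C9=C10 bond in place. VO(acac)2/t-BuOOH epoxidation directed by the homoallylic C6 hydroxyl would deliver oxygen to the α face of the exocyclic alkene and give spiro-epoxide F2. LiEt3BH would open the oxirane at its CH2 to give the 6,8-cis diol F3. Acylation of the only secondary hydroxyl of F3 with 20 (Et3N, DMAP, CH2Cl2) gives 24.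

2. Step 3. What may go wrong: enolisation of the β-keto acetal with loss of methoxide, β-hydride reduction of the hindered ketone by the secondary organometallic, or poor facial selectivity because the 1-silylvinyl group crowds the α face. The fallback sets out from 7 and returns at 9. Isopropenylmagnesium bromide with CeCl3 (smaller nucleophile, no β-hydrogen) would add to 7 to give allylic alcohol F4. Hydroxyl-directed hydrogenation of the isopropenyl group with [Ir(cod)(PCy3)(py)]PF6 and H2 (CH2Cl2, 0 °C) would leave the hindered silyl-substituted alkene on the opposite face and give 9.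

3. Step 8. What may go wrong: over-reduction of the diene, slow reduction of the neopentyl-type alkyne, or Z to E isomerisation on the catalyst. The fallback sets out from 13 and returns at 16, replacing steps 7 and 8. Rhodium-catalysed trans-hydroboration of the terminal alkyne of 13 (pinacolborane, [Rh(cod)Cl]2, P(i-Pr)3, Et3N) would give (Z)-alkenylboronate F5 with the cis geometry already in place. Suzuki–Miyaura coupling of F5 with 14 (Pd(dppf)Cl2, K3PO4, THF/H2O) would give 16 with retention of the Z geometry.

Further compounds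
F1 | step 11 | (3R,3aS,4S,8aR)-8a-methyl-6-methylidene-3-(propan-2-yl)-3-[(triethylsilyl)oxy]-1,2,3,3a,4,5,6,8a-octahydroazulen-4-ol | O[C@H]1CC(=C)C=C[C@@]2(C)CC[C@@](O[Si](CC)(CC)CC)(C(C)C)[C@H]12
F2 | step 11 | spiro-epoxide of F1 at the exocyclic alkene (oxirane oxygen on the α face of C8, cis to the C6 hydroxyl) | O[C@H]1C[C@]3(CO3)C=C[C@@]2(C)CC[C@@](O[Si](CC)(CC)CC)(C(C)C)[C@H]12
F3 | step 11 | (3R,3aS,4S,6R,8aR)-6,8a-dimethyl-3-(propan-2-yl)-3-[(triethylsilyl)oxy]-1,2,3,3a,4,5,6,8a-octahydroazulene-4,6-diol | O[C@H]1C[C@@](C)(O)C=C[C@@]2(C)CC[C@@](O[Si](CC)(CC)CC)(C(C)C)[C@H]12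
F4 | step 3 | (1S,2R,3S)-2-(dimethoxymethyl)-3-methyl-1-(prop-1-en-2-yl)-3-[1-(trimethylsilyl)ethenyl]cyclopentan-1-ol | C=C([Si](C)(C)C)[C@@]1(C)CC[C@@](O)(C(C)=C)[C@@H]1C(OC)OC
F5 | step 8 | (1R,2R,5R)-2-methyl-5-(propan-2-yl)-2-[(Z)-2-(4,4,5,5-tetramethyl-1,3,2-dioxaborolan-2-yl)ethenyl]-5-[(triethylsilyl)oxy]cyclopentane-1-carbaldehyde | CC1(C)OB(/C=C\[C@@]2(C)CC[C@@](O[Si](CC)(CC)CC)(C(C)C)[C@@H]2C=O)OC1(C)C
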